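**Plan**

- Retrosynthesis: the bond from C3 of the lactone ring to the ketone carbon is cut first (C-acylation of a preformed 6-methyloxane-2,4-dione by a chain acid). Then, in one operation, the bond between the allylic CH2 and the far alkene carbon and the C–CH3 bond of the lone methyl-bearing methine are cut.
- Enabling feature: that methine lies one CH2 from the E-disubstituted alkene and three carbons before the ketone carbonyl. It is therefore a 2-methylalkyl metal made from pent-4-en-1-ol and AlMe3, and the alkene is an (E)-alkenyl iodide; the six-membered lactone takes no part.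
- The iodide is cut at the bond between the carboxyl-bearing CH and its alkene carbon (vinyl cuprate opening of an epoxy alcohol, then Takai olefination) and at the carbinol–α-carbon bond (made as a Wittig alkene).
- Forward: iodide from (S)-2-methylbutan-1-ol (steps 1–8), chain union (step 10), left carboxyl unveiled and masked as tert-butyl ester, right carboxyl unveiled, acylation of the separately lactonised ring (the only ring, steps 16–17), acidolysis.
- Stereochemistry: the sec-butyl centre comes from (S)-2-methylbutan-1-ol. The carbinol and α-carbon come from Sharpless epoxidation with D-(−)-diisopropyl tartrate and SN2 inversion at C2. The methyl methine comes from the zirconocene enantiomer, the lactone centre from methyl (R)-3-hydroxybutanoate, and the E-alkene from Takai olefination, retained in the coupling.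

Key step: step 10

Remark: the lactone of the target is written as its 4-hydroxy-5,6-dihydro-2H-pyran-2-one (enol) tautomer and ring precursor 27 as the 2,4-dione tautomer; PMB = 4-methoxybenzyl, TBS = tert-butyldimethylsilyl.

**Route**

Step 1
Reactants: 1 (S)-2-methylbutan-1-ol
Product: 3 ethyl (2E,4S)-4-methylhex-2-enoate, via (S)-2-methylbutanal 2 (not isolated)
Conditions: (COCl)2, DMSO, CH2Cl2, −78 °C; iPr2NEt, −78→0 °C; then Ph3P=CHCO2Et, 0 °C→rt
Reagents that add atoms: ethyl (triphenylphosphoranylidene)acetate, CCOC(=O)C=P(c1ccccc1)(c1ccccc1)c1ccccc1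
Why: Swern oxidation followed in the same flask by Wittig olefination with the stabilised ylide should trap the volatile, easily racemised aldehyde 2 at once and give the E-enoate without touching the (S) centre.

Step 2
Reactants: 3 ethyl (2E,4S)-4-methylhex-2-enoate
Product: 4 (2E,4S)-4-methylhex-2-en-1-ol
Conditions: iBu2AlH (2.2 equiv), CH2Cl2, −78 °C; aq. potassium sodium tartrate
Reagents that add atoms: none
Why: 1,2-reduction of an enoate by iBu2AlH at low temperature is the standard route to the allylic alcohol and leaves the alkene geometry and the stereocentre intact.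

Step 3
Reactants: 4 (2E,4S)-4-methylhex-2-en-1-ol
Product: 5 [(2R,3R)-3-[(2S)-butan-2-yl]oxiran-2-yl]methanol
Conditions: Ti(OiPr)4 (cat.), D-(−)-diisopropyl tartrate (cat.), tBuOOH, 4 Å molecular sieves, CH2Cl2, −20 °C
Reagents that add atoms: tert-butyl hydroperoxide, CC(C)(C)OO
Why: In the Sharpless asymmetric epoxidation the titanium tartrate complex of the D-(−)-tartrate delivers oxygen to the face of the E-allylic alcohol that gives the (2R,3R)-epoxide, reagent control overriding the small bias of the sec-butyl centre.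

Step 4
Reactants: 5 [(2R,3R)-3-[(2S)-butan-2-yl]oxiran-2-yl]methanol
Product: 6 (2S,3R,4S)-2-ethenyl-4-methylhexane-1,3-diol
Conditions: CH2=CHMgBr (excess), CuI (cat.), THF/Et2O, −30→0 °C; aq. NH4Cl
Reagents that add atoms: vinylmagnesium bromide, C=C[Mg]Br
Why: Copper-catalysed SN2 opening of the 2,3-epoxy alcohol by the vinyl Grignard reagent should occur at C2, away from the branched sec-butyl group on C3, with inversion, which places the vinyl group anti to the retained carbinol.

Step 5
Reactants: 6 (2S,3R,4S)-2-ethenyl-4-methylhexane-1,3-diol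
Product: 7 (2S,3R,4S)-2-ethenyl-1-[(4-methoxybenzyl)oxy]-4-methylhexan-3-ol
Conditions: Bu2SnO, toluene, reflux (−H2O); then PMBCl, Bu4NI, toluene, 90 °C
Reagents that add atoms: 4-methoxybenzyl chloride, COc1ccc(CCl)cc1
Why: Stannylene-mediated regioselective etherification alkylates the dibutylstannylene acetal of the 1,3-diol at the less hindered primary oxygen and leaves the secondary alcohol free.

Step 6
Reactants: 7 (2S,3R,4S)-2-ethenyl-1-[(4-methoxybenzyl)oxy]-4-methylhexan-3-ol
Product: 8 tert-butyl{[(3S,4R,5S)-3-{[(4-methoxybenzyl)oxy]methyl}-5-methylhept-1-en-4-yl]oxy}dimethylsilane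
Conditions: TBSOTf, 2,6-lutidine, CH2Cl2, −78→0 °C
Reagents that add atoms: tert-butyldimethylsilyl trifluoromethanesulfonate, CC(C)(C)[Si](C)(C)OS(=O)(=O)C(F)(F)F
Why: Silylation of a hindered secondary alcohol with the silyl triflate and 2,6-lutidine is routine and does not affect the PMB ether or the alkene.

Step 7
Reactants: 8 tert-butyl{[(3S,4R,5S)-3-{[(4-methoxybenzyl)oxy]methyl}-5-methylhept-1-en-4-yl]oxy}dimethylsilane
Product: 9 (2S,3R,4S)-3-[(tert-butyldimethylsilyl)oxy]-2-{[(4-methoxybenzyl)oxy]methyl}-4-methylhexanal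
Conditions: OsO4 (cat.), NaIO4, 2,6-lutidine, dioxane/H2O, rt
Reagents that add atoms: osmium tetroxide, O=[Os](=O)(=O)=O; sodium periodate, [Na+].[O-]I(=O)(=O)=O
Why: Lemieux–Johnson cleavage (dihydroxylation then periodate scission) of the terminal alkene under 2,6-lutidine buffering should give the α-branched aldehyde without epimerisation or β-elimination.

Step 8
Reactants: 9 (2S,3R,4S)-3-[(tert-butyldimethylsilyl)oxy]-2-{[(4-methoxybenzyl)oxy]methyl}-4-methylhexanal; 10 iodoform
Product: 11 tert-butyl{[(1E,3S,4R,5S)-1-iodo-3-{[(4-methoxybenzyl)oxy]methyl}-5-methylhept-1-en-4-yl]oxy}dimethylsilane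
Conditions: CrCl2 (excess), THF/dioxane, 0 °C→rt
Reagents that add atoms: none
Why: In the Takai olefination the gem-dichromium species from CHI3 and CrCl2 adds to the aldehyde and eliminates to the (E)-alkenyl iodide, the α-branch and the dioxane cosolvent favouring the E isomer.

Step 9
Reactants: 12 pent-4-en-1-ol
Product: 13 tert-butyldimethyl(pent-4-en-1-yloxy)silane
Conditions: TBSCl, imidazole, CH2Cl2, 0 °C→rt
Reagents that add atoms: tert-butyldimethylsilyl chloride, CC(C)(C)[Si](C)(C)Cl
Why: Imidazole-promoted silylation of a primary alcohol is standard and gives an ether that tolerates AlMe3.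

Step 10
Reactants: 13 tert-butyldimethyl(pent-4-en-1-yloxy)silane; 14 trimethylaluminium; 11 tert-butyl{[(1E,3S,4R,5S)-1-iodo-3-{[(4-methoxybenzyl)oxy]methyl}-5-methylhept-1-en-4-yl]oxy}dimethylsilane
Product: 17 (4R,6E,8S,9R,10S)-1,9-bis[(tert-butyldimethylsilyl)oxy]-8-{[(4-methoxybenzyl)oxy]methyl}-4,10-dimethyldodec-6-ene, via (R)-alkyldimethylalane 15 (not isolated), via (R)-alkylzinc triflate 16 (not isolated)
Conditions: 13 (2 equiv), AlMe3, (−)-bis(1-neomenthylindenyl)zirconium dichloride [(−)-(NMI)2ZrCl2, 5 mol%], methylaluminoxane (MeAlO)n, CH2Cl2, 0→23 °C; CH2Cl2 and excess AlMe3 removed in vacuo; Zn(OTf)2, DMF, 70 °C; then 11 (1 equiv), PdCl2(DPEphos) [DPEphos = bis(2-diphenylphosphinophenyl) ether, 5 mol%], iBu2AlH (10 mol%), DMF, 23→70 °C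
Reagents that add atoms: none
Why: The methylzirconocene cation formed from (−)-(NMI)2ZrCl2, AlMe3 and methylaluminoxane inserts the terminal alkene of 13 into its Zr–CH3 bond, methyl going to the internal carbon, and Zr-to-Al exchange releases alane 15; after excess AlMe3 is stripped off, Zn(OTf)2 in DMF passes the primary alkyl group to zinc (16), and zerovalent palladium from PdCl2(DPEphos)/iBu2AlH joins it to 11 by oxidative addition into the C–I bond, transmetalation and reductive elimination. The closest known reaction type is the zirconium-catalysed asymmetric carboalumination of 1-alkenes run in one flask with a palladium-catalysed Negishi alkenylation. No ring is closed; the new bonds are the C–CH3 bond and the bond between the allylic CH2 and the alkene carbon that carried iodine. The new methyl-bearing centre (4R) is set only by the zirconocene enantiomer, the (−)-form being the one that turns 1-alkenes into (R)-2-methylalkyl alanes, and the three centres of 11 take no part. The step needs enantioface selectivity, methyl delivery to the internal alkene carbon, transfer of the 2-methylalkyl group instead of a methyl group and retention of the E geometry; these rest on the catalyst, on the monosubstituted alkene of 13, on removal of AlMe3 with 15 kept in excess over 11, and on the stereospecific palladium cycle with the wide-bite-angle DPEphos ligand, for which the C–I bond of 11 is the only reactive site. The minor (4S)-epimer expected from imperfect face selection should be removed by preparative chromatography at alcohol 18.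

Step 11
Reactants: 17 (4R,6E,8S,9R,10S)-1,9-bis[(tert-butyldimethylsilyl)oxy]-8-{[(4-methoxybenzyl)oxy]methyl}-4,10-dimethyldodec-6-ene
Product: 18 (2S,3R,4S)-3-[(tert-butyldimethylsilyl)oxy]-2-[(1E,4R)-7-[(tert-butyldimethylsilyl)oxy]-4-methylhept-1-en-1-yl]-4-methylhexan-1-ol
Conditions: DDQ, CH2Cl2/pH 7 phosphate buffer, 0 °C
Reagents that add atoms: none
Why: Oxidative PMB cleavage by DDQ (electron transfer from the electron-rich arene, then hydrolysis of the oxocarbenium ion) is orthogonal to both silyl ethers and to the isolated alkene.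

Step 12
Reactants: 18 (2S,3R,4S)-3-[(tert-butyldimethylsilyl)oxy]-2-[(1E,4R)-7-[(tert-butyldimethylsilyl)oxy]-4-methylhept-1-en-1-yl]-4-methylhexan-1-ol
Product: 20 (2R,3R,4S)-3-[(tert-butyldimethylsilyl)oxy]-2-[(1E,4R)-7-[(tert-butyldimethylsilyl)oxy]-4-methylhept-1-en-1-yl]-4-methylhexanoic acid, via chain aldehyde 19 (not isolated)
Conditions: TEMPO (cat.), PhI(OAc)2, MeCN/pH 7 phosphate buffer, 0 °C→rt
Reagents that add atoms: water, O
Why: Oxoammonium (TEMPO/PhI(OAc)2) oxidation in the presence of water takes the primary alcohol through aldehyde 19 and its hydrate to the acid under near-neutral conditions that should spare the α-vinyl stereocentre, the alkene and the silyl ethers.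

Step 13
Reactants: 20 (2R,3R,4S)-3-[(tert-butyldimethylsilyl)oxy]-2-[(1E,4R)-7-[(tert-butyldimethylsilyl)oxy]-4-methylhept-1-en-1-yl]-4-methylhexanoic acid
Product: 21 tert-butyl (2R,3R,4S)-3-[(tert-butyldimethylsilyl)oxy]-2-[(1E,4R)-7-[(tert-butyldimethylsilyl)oxy]-4-methylhept-1-en-1-yl]-4-methylhexanoate
Conditions: tert-butyl N,N'-diisopropylcarbamimidate, CH2Cl2, rt
Reagents that add atoms: tert-butyl N,N'-diisopropylcarbamimidate, CC(C)N=C(OC(C)(C)C)NC(C)C
Why: Isourea esterification proceeds by protonation of the isourea by the acid and tert-butyl transfer to the carboxylate, so no base and no carboxyl activation can epimerise the α-centre.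

Step 14
Reactants: 21 tert-butyl (2R,3R,4S)-3-[(tert-butyldimethylsilyl)oxy]-2-[(1E,4R)-7-[(tert-butyldimethylsilyl)oxy]-4-methylhept-1-en-1-yl]-4-methylhexanoate
Product: 22 tert-butyl (2R,3R,4S)-3-[(tert-butyldimethylsilyl)oxy]-2-[(1E,4R)-7-hydroxy-4-methylhept-1-en-1-yl]-4-methylhexanoate
Conditions: HF·pyridine, pyridine, THF, 0 °C
Reagents that add atoms: none
Why: Buffered HF·pyridine cleaves the unhindered primary silyl ether much faster than the secondary one flanked by two branched carbons (steric differentiation of TBS ethers), and the tert-butyl ester is inert.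

Step 15
Reactants: 22 tert-butyl (2R,3R,4S)-3-[(tert-butyldimethylsilyl)oxy]-2-[(1E,4R)-7-hydroxy-4-methylhept-1-en-1-yl]-4-methylhexanoate
Product: 24 (4R,5E,7R,8R,9S)-7-(tert-butoxycarbonyl)-8-[(tert-butyldimethylsilyl)oxy]-4,9-dimethylundec-5-enoic acid, via terminal aldehyde 23 (not isolated)
Conditions: TEMPO (cat.), PhI(OAc)2, MeCN/pH 7 phosphate buffer, 0 °C→rt
Reagents that add atoms: water, O
Why: The same oxoammonium oxidation converts the unhindered primary alcohol through aldehyde 23 into the acid and touches neither the tert-butyl ester nor the secondary silyl ether.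

Step 16
Reactants: 25 methyl (R)-3-hydroxybutanoate
Product: 26 tert-butyl (5R)-5-hydroxy-3-oxohexanoate
Conditions: LiN(iPr)2 (4 equiv), tBuOAc (4 equiv), THF, −78 °C; then 25, −78→−30 °C; aq. NH4Cl
Reagents that add atoms: tert-butyl acetate, CC(=O)OC(C)(C)C
Why: In this crossed Claisen condensation the excess lithium enolate of tert-butyl acetate first deprotonates the hydroxyl and then acylates at the methyl ester, the carbinol centre taking no part.

Step 17
Reactants: 26 tert-butyl (5R)-5-hydroxy-3-oxohexanoate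
Product: 27 (6R)-6-methyloxane-2,4-dione
Conditions: CF3CO2H, CH2Cl2, rt
Reagents that add atoms: none
Why: Acidolysis of the tert-butyl ester and lactonisation of the δ-hydroxy β-keto acid close the six-membered ring by 6-exo-trig acyl substitution with the carbinol C–O bond, and hence the (R) configuration, untouched.

Step 18
Reactants: 24 (4R,5E,7R,8R,9S)-7-(tert-butoxycarbonyl)-8-[(tert-butyldimethylsilyl)oxy]-4,9-dimethylundec-5-enoic acid; 27 (6R)-6-methyloxane-2,4-dione
Product: 28 tert-butyl (2R,3R,4S)-3-[(tert-butyldimethylsilyl)oxy]-2-[(1E,4R)-7-[(6R)-4-hydroxy-6-methyl-2-oxo-5,6-dihydro-2H-pyran-3-yl]-4-methyl-7-oxohept-1-en-1-yl]-4-methylhexanoate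
Conditions: DCC, DMAP, CH2Cl2, 0 °C→rt
Reagents that add atoms: none
Why: Carbodiimide activation gives the enol ester at O4 of 27, which DMAP relays to C3 (O-to-C acyl migration, the established DCC/DMAP C-acylation of cyclic 1,3-diones) to give the chelated 3-acyl-4-hydroxy lactone, only the free carboxyl of 24 being open to activation.

Step 19
Reactants: 28 tert-butyl (2R,3R,4S)-3-[(tert-butyldimethylsilyl)oxy]-2-[(1E,4R)-7-[(6R)-4-hydroxy-6-methyl-2-oxo-5,6-dihydro-2H-pyran-3-yl]-4-methyl-7-oxohept-1-en-1-yl]-4-methylhexanoate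
Product: 30 (2R,3R,4S)-3-hydroxy-2-[(1E,4R)-7-[(6R)-4-hydroxy-6-methyl-2-oxo-5,6-dihydro-2H-pyran-3-yl]-4-methyl-7-oxohept-1-en-1-yl]-4-methylhexanoic acid, via silyl ether acid 29 (not isolated)
Conditions: CF3CO2H/CH2Cl2, 0 °C→rt; concentrate; 48% aq. HF, MeCN, rt
Reagents that add atoms: none
Why: Acidolysis (loss of the tert-butyl cation) frees the carboxylic acid and HF then removes the hindered secondary silyl ether, and since no base is present the α-vinyl centre and the β-hydroxy acid should survive.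

**Compound list**

1 | (S)-2-methylbutan-1-ol | CC[C@H](C)CO | starting material
2 | (S)-2-methylbutanal | CC[C@H](C)C=O | intermediate
3 | ethyl (2E,4S)-4-methylhex-2-enoate | CC[C@H](C)/C=C/C(=O)OCC | intermediate
4 | (2E,4S)-4-methylhex-2-en-1-ol | CC[C@H](C)/C=C/CO | intermediate
5 | [(2R,3R)-3-[(2S)-butan-2-yl]oxiran-2-yl]methanol | CC[C@H](C)[C@H]1O[C@@H]1CO | intermediate
6 | (2S,3R,4S)-2-ethenyl-4-methylhexane-1,3-diol | CC[C@H](C)[C@@H](O)[C@@H](C=C)CO | intermediate
7 | (2S,3R,4S)-2-ethenyl-1-[(4-methoxybenzyl)oxy]-4-methylhexan-3-ol | CC[C@H](C)[C@@H](O)[C@@H](C=C)COCc1ccc(OC)cc1 | intermediate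
8 | tert-butyl{[(3S,4R,5S)-3-{[(4-methoxybenzyl)oxy]methyl}-5-methylhept-1-en-4-yl]oxy}dimethylsilane | CC[C@H](C)[C@@H](O[Si](C)(C)C(C)(C)C)[C@@H](C=C)COCc1ccc(OC)cc1 | intermediate
9 | (2S,3R,4S)-3-[(tert-butyldimethylsilyl)oxy]-2-{[(4-methoxybenzyl)oxy]methyl}-4-methylhexanal | CC[C@H](C)[C@@H](O[Si](C)(C)C(C)(C)C)[C@@H](C=O)COCc1ccc(OC)cc1 | intermediate
10 | iodoform | IC(I)I | starting material
11 | tert-butyl{[(1E,3S,4R,5S)-1-iodo-3-{[(4-methoxybenzyl)oxy]methyl}-5-methylhept-1-en-4-yl]oxy}dimethylsilane | CC[C@H](C)[C@@H](O[Si](C)(C)C(C)(C)C)[C@@H](/C=C/I)COCc1ccc(OC)cc1 | intermediate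
12 | pent-4-en-1-ol | C=CCCCO | starting material
13 | tert-butyldimethyl(pent-4-en-1-yloxy)silane | C=CCCCO[Si](C)(C)C(C)(C)C | intermediate
14 | trimethylaluminium | C[Al](C)C | starting material
15 | {(2R)-5-[(tert-butyldimethylsilyl)oxy]-2-methylpentyl}dimethylalane | C[Al](C)C[C@H](C)CCCO[Si](C)(C)C(C)(C)C | intermediate
16 | {(2R)-5-[(tert-butyldimethylsilyl)oxy]-2-methylpentyl}zinc trifluoromethanesulfonate | FC(F)(F)S(=O)(=O)O[Zn]C[C@H](C)CCCO[Si](C)(C)C(C)(C)C | intermediate
17 | (4R,6E,8S,9R,10S)-1,9-bis[(tert-butyldimethylsilyl)oxy]-8-{[(4-methoxybenzyl)oxy]methyl}-4,10-dimethyldodec-6-ene | CC[C@H](C)[C@@H](O[Si](C)(C)C(C)(C)C)[C@@H](/C=C/C[C@H](C)CCCO[Si](C)(C)C(C)(C)C)COCc1ccc(OC)cc1 | intermediate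
18 | (2S,3R,4S)-3-[(tert-butyldimethylsilyl)oxy]-2-[(1E,4R)-7-[(tert-butyldimethylsilyl)oxy]-4-methylhept-1-en-1-yl]-4-methylhexan-1-ol | CC[C@H](C)[C@@H](O[Si](C)(C)C(C)(C)C)[C@@H](/C=C/C[C@H](C)CCCO[Si](C)(C)C(C)(C)C)CO | intermediate
19 | (2R,3R,4S)-3-[(tert-butyldimethylsilyl)oxy]-2-[(1E,4R)-7-[(tert-butyldimethylsilyl)oxy]-4-methylhept-1-en-1-yl]-4-methylhexanal | CC[C@H](C)[C@@H](O[Si](C)(C)C(C)(C)C)[C@@H](/C=C/C[C@H](C)CCCO[Si](C)(C)C(C)(C)C)C=O | intermediate
20 | (2R,3R,4S)-3-[(tert-butyldimethylsilyl)oxy]-2-[(1E,4R)-7-[(tert-butyldimethylsilyl)oxy]-4-methylhept-1-en-1-yl]-4-methylhexanoic acid | CC[C@H](C)[C@@H](O[Si](C)(C)C(C)(C)C)[C@@H](/C=C/C[C@H](C)CCCO[Si](C)(C)C(C)(C)C)C(=O)O | intermediate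
21 | tert-butyl (2R,3R,4S)-3-[(tert-butyldimethylsilyl)oxy]-2-[(1E,4R)-7-[(tert-butyldimethylsilyl)oxy]-4-methylhept-1-en-1-yl]-4-methylhexanoate | CC[C@H](C)[C@@H](O[Si](C)(C)C(C)(C)C)[C@@H](/C=C/C[C@H](C)CCCO[Si](C)(C)C(C)(C)C)C(=O)OC(C)(C)C | intermediate
22 | tert-butyl (2R,3R,4S)-3-[(tert-butyldimethylsilyl)oxy]-2-[(1E,4R)-7-hydroxy-4-methylhept-1-en-1-yl]-4-methylhexanoate | CC[C@H](C)[C@@H](O[Si](C)(C)C(C)(C)C)[C@@H](/C=C/C[C@H](C)CCCO)C(=O)OC(C)(C)C | intermediate
23 | tert-butyl (2R,3R,4S)-3-[(tert-butyldimethylsilyl)oxy]-4-methyl-2-[(1E,4R)-4-methyl-7-oxohept-1-en-1-yl]hexanoate | CC[C@H](C)[C@@H](O[Si](C)(C)C(C)(C)C)[C@@H](/C=C/C[C@H](C)CCC=O)C(=O)OC(C)(C)C | intermediate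
24 | (4R,5E,7R,8R,9S)-7-(tert-butoxycarbonyl)-8-[(tert-butyldimethylsilyl)oxy]-4,9-dimethylundec-5-enoic acid | CC[C@H](C)[C@@H](O[Si](C)(C)C(C)(C)C)[C@@H](/C=C/C[C@H](C)CCC(=O)O)C(=O)OC(C)(C)C | intermediate
25 | methyl (R)-3-hydroxybutanoate | C[C@@H](O)CC(=O)OC | starting material
26 | tert-butyl (5R)-5-hydroxy-3-oxohexanoate | C[C@@H](O)CC(=O)CC(=O)OC(C)(C)C | intermediate
27 | (6R)-6-methyloxane-2,4-dione | C[C@@H]1CC(=O)CC(=O)O1 | intermediate
28 | tert-butyl (2R,3R,4S)-3-[(tert-butyldimethylsilyl)oxy]-2-[(1E,4R)-7-[(6R)-4-hydroxy-6-methyl-2-oxo-5,6-dihydro-2H-pyran-3-yl]-4-methyl-7-oxohept-1-en-1-yl]-4-methylhexanoate | CC[C@H](C)[C@@H](O[Si](C)(C)C(C)(C)C)[C@@H](/C=C/C[C@H](C)CCC(=O)C1=C(O)C[C@@H](C)OC1=O)C(=O)OC(C)(C)C | intermediate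
29 | (2R,3R,4S)-3-[(tert-butyldimethylsilyl)oxy]-2-[(1E,4R)-7-[(6R)-4-hydroxy-6-methyl-2-oxo-5,6-dihydro-2H-pyran-3-yl]-4-methyl-7-oxohept-1-en-1-yl]-4-methylhexanoic acid | CC[C@H](C)[C@@H](O[Si](C)(C)C(C)(C)C)[C@@H](/C=C/C[C@H](C)CCC(=O)C1=C(O)C[C@@H](C)OC1=O)C(=O)O | intermediate
30 | (2R,3R,4S)-3-hydroxy-2-[(1E,4R)-7-[(6R)-4-hydroxy-6-methyl-2-oxo-5,6-dihydro-2H-pyran-3-yl]-4-methyl-7-oxohept-1-en-1-yl]-4-methylhexanoic acid | CC[C@H](C)[C@@H](O)[C@@H](/C=C/C[C@H](C)CCC(=O)C1=C(O)C[C@@H](C)OC1=O)C(=O)O | target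

**Count and risks**

Total step count: 19. Longest linear sequence: 16 steps (steps 1–8, 10–15, 18 and 19).

Steps most likely to fail:

1. Step 10. The methylalumination may proceed with only moderate enantioface selectivity, so that the epimer at the methyl-bearing carbon is hard to remove. In the coupling stage, methyl groups on aluminium or zinc may be transferred in competition with the 2-methylalkyl group, or transmetalation may stay incomplete, which wastes iodide 11. Fallback, setting out from 13 and coming back at 17: the same zirconium-catalysed methylalumination is followed by oxidation of the alane with O2 to (2R)-5-[(tert-butyldimethylsilyl)oxy]-2-methylpentan-1-ol F1. Its enantiomeric purity is raised by acetylation with vinyl acetate and Pseudomonas cepacia lipase, which is expected to convert the minor enantiomer faster into (2S)-5-[(tert-butyldimethylsilyl)oxy]-2-methylpentyl acetate F2, which is discarded. F1 is converted with I2, PPh3 and imidazole into tert-butyl{[(4R)-5-iodo-4-methylpentyl]oxy}dimethylsilane F3. Zinc dust activated with LiCl in THF inserts to give {(2R)-5-[(tert-butyldimethylsilyl)oxy]-2-methylpentyl}zinc iodide F4, and Negishi coupling of F4 with 11 under Pd(PPh3)4 catalysis gives 17.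

2. Step 18. Acyl transfer may stop at the O4 enol ester, or the activated acid may rearrange to the N-acylurea, so that the bond from C3 of the ring to the ketone carbon does not form. Fallback, setting out from 24 and coming back at 28, with the ring built on the chain instead of being acylated: condensation of 24 with Meldrum's acid (DCC, DMAP, CH2Cl2) gives the acyl Meldrum's acid tert-butyl (2R,3R,4S)-3-[(tert-butyldimethylsilyl)oxy]-2-[(1E,4R)-7-(2,2-dimethyl-4,6-dioxo-1,3-dioxan-5-ylidene)-7-hydroxy-4-methylhept-1-en-1-yl]-4-methylhexanoate F5. Heating F5 with methyl (R)-3-hydroxybutanoate 25 in toluene (acylketene formation and trapping by the hydroxyl) gives the β-keto ester (2R)-4-methoxy-4-oxobutan-2-yl (6R,7E,9R,10R,11S)-9-(tert-butoxycarbonyl)-10-[(tert-butyldimethylsilyl)oxy]-6,11-dimethyl-3-oxotridec-7-enoate F6. Dieckmann cyclisation of F6 with KOtBu in tBuOH/THF at rt closes the lactone onto the methyl ester and gives 28.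

3. Step 8. Addition of the gem-dichromium reagent to the hindered α-branched aldehyde may be slow, so that E/Z mixtures, α-epimerisation or β-elimination of the PMB-oxy group under the Lewis-acidic chromium salts compete. Fallback, setting out from 9 and coming back at 11: Ohira–Bestmann homologation (dimethyl (1-diazo-2-oxopropyl)phosphonate, K2CO3, MeOH, 0 °C) gives the terminal alkyne tert-butyl{[(3S,4R,5S)-3-{[(4-methoxybenzyl)oxy]methyl}-5-methylhept-1-yn-4-yl]oxy}dimethylsilane F7. Hydrozirconation with Cp2Zr(H)Cl in THF gives the (E)-alkenylzirconocene chloride F8 by syn addition, and iodinolysis with I2 gives 11 with the E geometry fixed.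

Further compounds
F1 | step 10 | (2R)-5-[(tert-butyldimethylsilyl)oxy]-2-methylpentan-1-ol | OC[C@H](C)CCCO[Si](C)(C)C(C)(C)C
F2 | step 10 | (2S)-5-[(tert-butyldimethylsilyl)oxy]-2-methylpentyl acetate | CC(=O)OC[C@@H](C)CCCO[Si](C)(C)C(C)(C)C
F3 | step 10 | tert-butyl{[(4R)-5-iodo-4-methylpentyl]oxy}dimethylsilane | IC[C@H](C)CCCO[Si](C)(C)C(C)(C)C
F4 | step 10 | {(2R)-5-[(tert-butyldimethylsilyl)oxy]-2-methylpentyl}zinc iodide | I[Zn]C[C@H](C)CCCO[Si](C)(C)C(C)(C)C
F5 | step 18 | tert-butyl (2R,3R,4S)-3-[(tert-butyldimethylsilyl)oxy]-2-[(1E,4R)-7-(2,2-dimethyl-4,6-dioxo-1,3-dioxan-5-ylidene)-7-hydroxy-4-methylhept-1-en-1-yl]-4-methylhexanoate | CC[C@H](C)[C@@H](O[Si](C)(C)C(C)(C)C)[C@@H](/C=C/C[C@H](C)CCC(O)=C1C(=O)OC(C)(C)OC1=O)C(=O)OC(C)(C)C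
F6 | step 18 | (2R)-4-methoxy-4-oxobutan-2-yl (6R,7E,9R,10R,11S)-9-(tert-butoxycarbonyl)-10-[(tert-butyldimethylsilyl)oxy]-6,11-dimethyl-3-oxotridec-7-enoate | CC[C@H](C)[C@@H](O[Si](C)(C)C(C)(C)C)[C@@H](/C=C/C[C@H](C)CCC(=O)CC(=O)O[C@H](C)CC(=O)OC)C(=O)OC(C)(C)C
F7 | step 8 | tert-butyl{[(3S,4R,5S)-3-{[(4-methoxybenzyl)oxy]methyl}-5-methylhept-1-yn-4-yl]oxy}dimethylsilane | CC[C@H](C)[C@@H](O[Si](C)(C)C(C)(C)C)[C@@H](C#C)COCc1ccc(OC)cc1
F8 | step 8 | chlorido{(1E,3S,4R,5S)-4-[(tert-butyldimethylsilyl)oxy]-3-{[(4-methoxybenzyl)oxy]methyl}-5-methylhept-1-en-1-yl}bis(cyclopentadienyl)zirconium | CC[C@H](C)[C@@H](O[Si](C)(C)C(C)(C)C)[C@@H](/C=C/[Zr](Cl)(C1C=CC=C1)C1C=CC=C1)COCc1ccc(OC)cc1
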